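The benzene ring is cut at C1–C2, C1–C6 and C4–C5 into three open-chain pieces: a zerovalent chromium benzyloxy(2-benzyloxyvinyl)carbene (C2–C4 with O2 and O4), 1-heptadecyne (C5, C6 and the pentadecyl chain) and one carbonyl ligand (C1 and O1). A single Dötz benzannulation assembles the ring and exploits the one difference among the three ring oxygens: O1, para to O4 and flanked by the C6 chain, comes from the carbonyl ligand and emerges as the only free phenol, while O2 and O4 arrive as benzyl ethers. Acetylation of O1 and neutral hydrogenolysis finish the target.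

Key step: step 4

Remark: the geometry of the enol ether in the carbene complex is erased on aromatisation, so the E isomer is planned but a Z contaminant would converge on the same phenol; carbonyl ligands are written Cr=C=O in SMILES, and the η6-arene complex 12 is written as two dot-separated parts because hapto bonding cannot be expressed.

Step 1
Reactants: 1 chromium hexacarbonyl; 2 ethynyltrimethylsilane
Product: 5 tetramethylammonium pentacarbonyl[1-oxido-3-(trimethylsilyl)prop-2-yn-1-ylidene]chromate, via lithium trimethylsilylacetylide 3 (not isolated), via lithium acylchromate 4 (not isolated)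
Conditions: n-BuLi, THF, −78 °C; Cr(CO)6, −78 °C → rt; then Me4NBr, degassed H2O, 0 °C
Reagents that add atoms: tetramethylammonium bromide, C[N+](C)(C)C.[Br-]
Why: First half of the Fischer carbene synthesis, in which the acetylide adds to a carbonyl ligand to give the acylchromate, and cation metathesis then gives the CH2Cl2-soluble tetramethylammonium salt that O-acylates cleanly.

Step 2
Reactants: 5 tetramethylammonium pentacarbonyl[1-oxido-3-(trimethylsilyl)prop-2-yn-1-ylidene]chromate; 6 benzyl alcohol
Product: 8 pentacarbonyl[1-(benzyloxy)-3-(trimethylsilyl)prop-2-yn-1-ylidene]chromium, via acetoxycarbene complex 7 (not isolated)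
Conditions: AcBr, CH2Cl2, −40 °C; then BnOH (1.1 equiv), −40 → −10 °C
Reagents that add atoms: none
Why: Acyloxycarbene route to higher alkoxy Fischer carbenes, in which O-acylation makes the carbene carbon anhydride-like and the alcohol displaces acetate by addition–elimination; without base and in the cold this attack should outrun conjugate addition to the silyl-capped triple bond.

Step 3
Reactants: 8 pentacarbonyl[1-(benzyloxy)-3-(trimethylsilyl)prop-2-yn-1-ylidene]chromium; 6 benzyl alcohol
Product: 10 pentacarbonyl[(2E)-1,3-bis(benzyloxy)prop-2-en-1-ylidene]chromium, via terminal alkynylcarbene complex 9 (not isolated)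
Conditions: BnOH (3 equiv), NaOBn (10 mol%), THF, −20 °C → rt
Reagents that add atoms: none
Why: Benzyloxide should cleave the carbene-activated C(sp)–Si bond and the freed alkynylcarbene should take up benzyl alcohol in an alkoxide-catalysed Michael addition, a known reaction of alkynyl(alkoxy)carbene complexes; the push–pull product should settle as the E enol ether, and any attack of benzyloxide at the carbene carbon is degenerate because both alkoxy groups are benzyloxy.

Step 4
Reactants: 10 pentacarbonyl[(2E)-1,3-bis(benzyloxy)prop-2-en-1-ylidene]chromium; 11 1-heptadecyne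
Product: 13 2,4-bis(benzyloxy)-6-pentadecylphenol, via tricarbonylchromium arene complex 12 (not isolated)
Conditions: 1-heptadecyne (2 equiv), t-BuOMe (0.5 M), 55 °C, Ar; then air, EtOAc, rt
Reagents that add atoms: none
Why: Loss of one CO from 10 opens a site for 1-heptadecyne, which inserts into the Cr=C bond (C4–C5) to give a chromium vinylcarbene; a carbonyl ligand then inserts (C1–C6) to give a chromium-bound dienylketene, which cyclises (C1–C2) and tautomerises to the phenol, held at first as its Cr(CO)3 complex 12 and freed by air. The closest known reaction type is the Dötz benzannulation of alkenyl(alkoxy)carbene complexes of zerovalent chromium with terminal alkynes. The one ring is closed by a 6π electrocyclisation of the dienylketene, so the whole event is a formal [3+2+1] assembly, and no stereocentre is formed. The step needs regiocontrol of the alkyne insertion, and the size difference between the pentadecyl chain and hydrogen should place the substituted alkyne carbon next to the CO-derived C1, so that the chain ends up ortho to the new hydroxyl. It also needs CO insertion to outrun cyclopentannulation, which the electron-releasing 2-benzyloxy group makes less certain; a high alkyne concentration in a weakly coordinating ether is chosen to favour the phenol path. The oxygen of the inserted CO appears as the only free hydroxyl, exactly at C1.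

Step 5
Reactants: 13 2,4-bis(benzyloxy)-6-pentadecylphenol
Product: 14 2,4-bis(benzyloxy)-6-pentadecylphenyl acetate
Conditions: Ac2O, pyridine, DMAP (cat.), CH2Cl2, 0 °C → rt
Reagents that add atoms: acetic anhydride, CC(=O)OC(C)=O
Why: DMAP-catalysed O-acylation of the only free hydroxyl, which should proceed despite the two flanking groups because O2 and O4 are blocked as benzyl ethers and no other nucleophile is present.

Step 6
Reactants: 14 2,4-bis(benzyloxy)-6-pentadecylphenyl acetate
Product: 15 2,4-dihydroxy-6-pentadecylphenyl acetate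
Conditions: H2 (1 atm), 10% Pd/C, EtOAc, rt
Reagents that add atoms: none
Why: Hydrogenolysis of both aryl benzyl ethers over palladium, run in a neutral aprotic solvent so that the aryl acetate stays intact and no base is present to carry the acetyl group to the neighbouring O2.

Compound list
1 | chromium hexacarbonyl | O=C=[Cr](=C=O)(=C=O)(=C=O)(=C=O)=C=O | starting material
2 | ethynyltrimethylsilane | C#C[Si](C)(C)C | starting material
3 | lithium trimethylsilylacetylide | [Li]C#C[Si](C)(C)C | intermediate
4 | lithium pentacarbonyl[1-oxido-3-(trimethylsilyl)prop-2-yn-1-ylidene]chromate | [Li+].[O-]C(C#C[Si](C)(C)C)=[Cr](=C=O)(=C=O)(=C=O)(=C=O)=C=O | intermediate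
5 | tetramethylammonium pentacarbonyl[1-oxido-3-(trimethylsilyl)prop-2-yn-1-ylidene]chromate | C[N+](C)(C)C.[O-]C(C#C[Si](C)(C)C)=[Cr](=C=O)(=C=O)(=C=O)(=C=O)=C=O | intermediate
6 | benzyl alcohol | OCc1ccccc1 | starting material
7 | pentacarbonyl[1-acetoxy-3-(trimethylsilyl)prop-2-yn-1-ylidene]chromium | CC(=O)OC(C#C[Si](C)(C)C)=[Cr](=C=O)(=C=O)(=C=O)(=C=O)=C=O | intermediate
8 | pentacarbonyl[1-(benzyloxy)-3-(trimethylsilyl)prop-2-yn-1-ylidene]chromium | O=C=[Cr](=C=O)(=C=O)(=C=O)(=C=O)=C(OCc1ccccc1)C#C[Si](C)(C)C | intermediate
9 | pentacarbonyl[1-(benzyloxy)prop-2-yn-1-ylidene]chromium | O=C=[Cr](=C=O)(=C=O)(=C=O)(=C=O)=C(OCc1ccccc1)C#C | intermediate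
10 | pentacarbonyl[(2E)-1,3-bis(benzyloxy)prop-2-en-1-ylidene]chromium | O=C=[Cr](=C=O)(=C=O)(=C=O)(=C=O)=C(OCc1ccccc1)/C=C/OCc1ccccc1 | intermediate
11 | 1-heptadecyne | C#CCCCCCCCCCCCCCCC | starting material
12 | tricarbonyl[η6-2,4-bis(benzyloxy)-6-pentadecylphenol]chromium | CCCCCCCCCCCCCCCc1cc(OCc2ccccc2)cc(OCc2ccccc2)c1O.O=C=[Cr](=C=O)=C=O | intermediate
13 | 2,4-bis(benzyloxy)-6-pentadecylphenol | CCCCCCCCCCCCCCCc1cc(OCc2ccccc2)cc(OCc2ccccc2)c1O | intermediate
14 | 2,4-bis(benzyloxy)-6-pentadecylphenyl acetate | CCCCCCCCCCCCCCCc1cc(OCc2ccccc2)cc(OCc2ccccc2)c1OC(C)=O | intermediate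
15 | 2,4-dihydroxy-6-pentadecylphenyl acetate | CCCCCCCCCCCCCCCc1cc(O)cc(O)c1OC(C)=O | target

Total step count: 6. Longest linear sequence: 6 steps (1 and 2 to 15).

Steps most likely to fail

Step 4. The electron-rich vinylcarbene may lose CO too slowly, or may cyclise without taking up a carbonyl ligand (cyclopentannulation), so that no phenol is formed. The fallback builds the same phenol by classical arene chemistry, setting out from benzyl alcohol 6 and rejoining the route at phenol 13. Purchased 5-pentadecylresorcinol (CCCCCCCCCCCCCCCc1cc(O)cc(O)c1) is etherified twice with 6 under Mitsunobu conditions (PPh3, DIAD, THF) to give 1,3-bis(benzyloxy)-5-pentadecylbenzene F1. Vilsmeier–Haack formylation (POCl3, DMF) at the ring position between the chain and one benzyloxy group should give 2,4-bis(benzyloxy)-6-pentadecylbenzaldehyde F2. Baeyer–Villiger oxidation with mCPBA in CH2Cl2 should give 2,4-bis(benzyloxy)-6-pentadecylphenyl formate F3, and methanolysis (K2CO3, MeOH) of F3 gives 13.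

Step 3. Cleavage of the C–Si bond may be incomplete, the terminal alkynylcarbene may oligomerise, or alkoxide may attack the carbonyl ligands and degrade the complex. The fallback makes the enol ether before chromium is introduced, setting out from chromium hexacarbonyl 1 and benzyl alcohol 6 and rejoining the route at phenol 13.
- Purchased benzyl vinyl ether (C=COCc1ccccc1) is brominated (Br2, CH2Cl2, −78 °C) to benzyl 1,2-dibromoethyl ether F4.
- Dehydrobromination with N,N-diethylaniline should give (Z)-1-(benzyloxy)-2-bromoethene F5.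
- Bromine–lithium exchange (t-BuLi, 2 equiv, THF, −78 °C) gives (Z)-2-(benzyloxy)vinyllithium F6.
- Addition of F6 to 1 gives lithium pentacarbonyl[(2Z)-3-(benzyloxy)-1-oxidoprop-2-en-1-ylidene]chromate F7, and Me4NBr converts it into tetramethylammonium pentacarbonyl[(2Z)-3-(benzyloxy)-1-oxidoprop-2-en-1-ylidene]chromate F8.
- AcBr at −40 °C gives pentacarbonyl[(2Z)-1-acetoxy-3-(benzyloxy)prop-2-en-1-ylidene]chromium F9, and 6 converts this into pentacarbonyl[(2Z)-1,3-bis(benzyloxy)prop-2-en-1-ylidene]chromium F10.
- F10 is used with 11 under the conditions of step 4 and should give 13 through 12, because the enol ether geometry is lost on aromatisation.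

Step 2. Benzyl alcohol may add to the triple bond of the very electrophilic acetoxycarbene, or that intermediate may decay before alcoholysis. The fallback forms the O–CH2 bond instead of the carbene carbon–oxygen bond, setting out from acylchromate 5 and benzyl alcohol 6 and coming back at carbene complex 8. Benzyl trifluoromethanesulfonate F11 is generated from 6 with Tf2O and 2,6-di-tert-butyl-4-methylpyridine in CH2Cl2 at −78 °C and alkylates the acylate oxygen of 5 directly.

Further compounds
F1 | step 4 | 1,3-bis(benzyloxy)-5-pentadecylbenzene | CCCCCCCCCCCCCCCc1cc(OCc2ccccc2)cc(OCc2ccccc2)c1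
F2 | step 4 | 2,4-bis(benzyloxy)-6-pentadecylbenzaldehyde | CCCCCCCCCCCCCCCc1cc(OCc2ccccc2)cc(OCc2ccccc2)c1C=O
F3 | step 4 | 2,4-bis(benzyloxy)-6-pentadecylphenyl formate | CCCCCCCCCCCCCCCc1cc(OCc2ccccc2)cc(OCc2ccccc2)c1OC=O
F4 | step 3 | benzyl 1,2-dibromoethyl ether | BrCC(Br)OCc1ccccc1
F5 | step 3 | (Z)-1-(benzyloxy)-2-bromoethene | Br/C=C\OCc1ccccc1
F6 | step 3 | (Z)-2-(benzyloxy)vinyllithium | [Li]/C=C\OCc1ccccc1
F7 | step 3 | lithium pentacarbonyl[(2Z)-3-(benzyloxy)-1-oxidoprop-2-en-1-ylidene]chromate | [Li+].[O-]C(/C=C\OCc1ccccc1)=[Cr](=C=O)(=C=O)(=C=O)(=C=O)=C=O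
F8 | step 3 | tetramethylammonium pentacarbonyl[(2Z)-3-(benzyloxy)-1-oxidoprop-2-en-1-ylidene]chromate | C[N+](C)(C)C.[O-]C(/C=C\OCc1ccccc1)=[Cr](=C=O)(=C=O)(=C=O)(=C=O)=C=O
F9 | step 3 | pentacarbonyl[(2Z)-1-acetoxy-3-(benzyloxy)prop-2-en-1-ylidene]chromium | CC(=O)OC(/C=C\OCc1ccccc1)=[Cr](=C=O)(=C=O)(=C=O)(=C=O)=C=O
F10 | step 3 | pentacarbonyl[(2Z)-1,3-bis(benzyloxy)prop-2-en-1-ylidene]chromium | O=C=[Cr](=C=O)(=C=O)(=C=O)(=C=O)=C(OCc1ccccc1)/C=C\OCc1ccccc1
F11 | step 2 | benzyl trifluoromethanesulfonate | O=S(=O)(OCc1ccccc1)C(F)(F)F
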